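The numbers in the tables come from a simulation with made-up constants; noise was put on by code.

To choose which reagent to feed slowly, first look at the fork at the substrate.

| flask | substrate | coupling partner | second reagent | third reagent | remark | time |
|---|---|---|---|---|---|---|
| eta | 0.050 M | 2 equiv | 0.95 equiv | 1.1 equiv | run made earlier |  |
| zeta | 0.050 M | 2 equiv | 0.47 equiv | 1.1 equiv | run made earlier |  |
| beta | 0.050 M | 2 equiv | 1.9 equiv | 1.1 equiv | run made earlier |  |
| gamma | 0.050 M | 3 equiv | 0.95 equiv | 1.1 equiv | run made earlier |  |
| autumn | 0.050 M | 2.00 equiv | 0.950 equiv | 1.10 equiv (fed, over 15 h) | all else is in the flask from the start; the feed brings no volume worth counting | 20 h |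
| summer | 0.050 M | 2.00 equiv | 0.950 equiv | 1.10 equiv | everything together at the start | 20 h |
| midnight | 0.050 M | 2.00 equiv (fed, over 15 h) | 0.950 equiv | 1.10 equiv | all else is in the flask from the start; the feed brings no volume worth counting | 20 h |

| run | time / h | side product / % | target / % |
|---|---|---|---|
| eta | 3.00 | 64.2 | 1.2 |
| eta | 6.00 | 64.2 | 2.7 |
| eta | 10.0 | 65.0 | 4.5 |
| eta | 12.0 | 65.2 | 5.5 |
| eta | 15.0 | 63.8 | 8.9 |
| eta | 20.0 | 64.5 | 11.1 |
| zeta | 2.50 | 37.8 | 1.2 |
| zeta | 5.00 | 39.3 | 0.4 |
| zeta | 8.00 | 39.3 | 1.7 |
| zeta | 10.0 | 39.4 | 0.6 |
| zeta | 12.0 | 38.6 | 3.2 |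
| zeta | 15.0 | 39.6 | 3.8 |
| beta | 1.33 | 81.7 | 0.1 |
| beta | 2.00 | 82.3 | 0.9 |
| beta | 4.00 | 82.6 | 3.0 |
| beta | 6.00 | 82.1 | 2.9 |
| beta | 10.0 | 83.2 | 6.0 |
| beta | 15.0 | 81.4 | 7.9 |
| gamma | 3.00 | 55.6 | 1.0 |
| gamma | 6.00 | 57.3 | 3.5 |
| gamma | 10.0 | 56.4 | 7.0 |
| gamma | 12.0 | 57.1 | 9.8 |
| gamma | 15.0 | 56.3 | 11.1 |

(scatter of a reading: 0.5 percentage points)

- the flask with the highest amount of side product, in percent of the substrate charged ("all alike" if they lie within 1.5 percentage points) (autumn / summer / midnight / all alike)
- final side product, as a percentage of the substrate charged, in autumn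
- final side product, as a percentage of the substrate charged, in summer
- final side product, as a percentage of the substrate charged, in midnight

- what was read earlier has a scatter of 0.5 percentage points, one standard deviation

In the eta run, side product reads 64.2% at 3.00 h and 64.5% at 20.0 h, so a fast burst is over by the first reading. I take the substrate to fork: one branch takes second reagent to side product, the other takes coupling partner on towards target. If each branch is first order in substrate and in its partner, substrate cancels from the ratio of rates. The fractions left by the fork then obey f_D = f_B^S, with f_D for second reagent, f_B for coupling partner, and S the selectivity factor, the ratio of the two rate constants.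

I assume that substrate not in side product took coupling partner. Eta then gives f_D = 0.321 and f_B = 0.823, so S = 5.81. The gamma run, with a different charge, gives 5.70.

Two views now part. The charge view says the same amounts give the same split, so the three flasks match eta near 64.5%. The feed view says the split follows the coupling partner present during the burst: midnight has received 0.400 equiv by 3.00 h, not 2.00 equiv.

The forecast takes the feed view: “Feeding coupling partner slowly removes that competitor during the burst”. It gives 65% (58% to 76%) for autumn, 64.5% (63.5% to 65.5%) for summer and 83% (73% to 92%) for midnight, so midnight leads.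

My own reckoning differs slightly. Define the effective charge b as the batch charge of coupling partner that gives the same split under the rule. For 83%, b must be 0.568 equiv, more than midnight has received by 3.00 h. So I lean above 83%, below what the 0.950 equiv of second reagent allows.

The simulation gives 64.5% for autumn, 64.5% for summer and 88.0% for midnight.

    substrate + coupling partner → intermediate A (k = 0.100 L mol⁻¹ min⁻¹)
    second reagent + intermediate A → intermediate B (k = 0.130 L mol⁻¹ min⁻¹)
    third reagent + intermediate B → target (k = 0.0170 L mol⁻¹ min⁻¹)
    substrate + second reagent → side product (k = 0.620 L mol⁻¹ min⁻¹)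

The charge view holds for autumn, where feeding third reagent leaves side product at 64.5%, level with summer. Midnight's 88.0% corresponds to b = 0.334 equiv, less than the 2.00 equiv charged. A neighbouring flask, midnight's recipe at 0.013 M substrate with the equivalents held, ends with 80.6% side product and 1.64% substrate. Its b is 0.638 equiv, more than midnight's.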